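The ladder is opened at the bond common to rings B and C. In ring A (the cyclohexane; C1 and C2 are the fusion carbons to ring B, C4 bears the octyl chain) all three substituents are cis, so the two ring-B carbons that also belong to ring C can be traced back to the ester carbonyl carbons of an all-cis cyclohexane-1,2-diester. One sodium/Me3SiCl acyloin coupling joins these two carbons and closes ring B as a 1,2-bis(silyloxy)cyclobutene without disturbing C1, C2 or C4. The precursor, dimethyl (1R,2S,4S)-4-(8-silyloxyoctyl)cyclohexane-1,2-dicarboxylate, comes from all-cis arene hydrogenation and resolution; rings C and D are then added together by a CuOTf-catalysed [2+2] photocycloaddition with cyclobutene.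

Key step: step 5

Remark: racemic 6 is drawn as its (1R,2S,4S) enantiomer, cyclobutene is made from cyclobutanol because it is not a routine catalogue item, and "ladderanyl" means tetracyclo[6.4.0.0(2,7).0(3,6)]dodecan-10-yl with all ring fusions cis, neighbouring rings anti and the octyl chain cis to ring B on ring A.

Step 1
Reactants: 1 oct-7-yn-1-ol
Product: 2 triisopropyl(oct-7-yn-1-yloxy)silane
Conditions: iPr3SiCl, imidazole, DMF, 0 °C to rt
Reagents that add atoms: chlorotriisopropylsilane, CC(C)[Si](Cl)(C(C)C)C(C)C
Why: Imidazole-promoted O-silylation of a primary alcohol; the hindered silyl ether is chosen because it must outlast the Sonogashira coupling, hydrogenation, sodium with Me3SiCl, borohydride, hot phosphite and 254 nm light before fluoride removes it.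

Step 2
Reactants: 2 triisopropyl(oct-7-yn-1-yloxy)silane; 3 dimethyl 4-bromophthalate
Product: 4 dimethyl 4-[8-(triisopropylsilyloxy)oct-1-yn-1-yl]phthalate
Conditions: PdCl2(PPh3)2 (2 mol%), CuI (4 mol%), Et3N/THF, degassed, 60 °C
Reagents that add atoms: none
Why: Sonogashira coupling; oxidative addition to zerovalent palladium is easy for an aryl bromide activated by two ester groups, and the esters and the silyl ether are inert.

Step 3
Reactants: 4 dimethyl 4-[8-(triisopropylsilyloxy)oct-1-yn-1-yl]phthalate
Product: 6 racemic dimethyl (1R*,2S*,4S*)-4-[8-(triisopropylsilyloxy)octyl]cyclohexane-1,2-dicarboxylate (all-cis), via saturated-chain phthalate 5 (not isolated)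
Conditions: H2 (50 bar), 5% Rh/C, MeOH, 40 °C; flash chromatography
Reagents that add atoms: none
Why: Heterogeneous hydrogenation: the alkyne is saturated first and the arene then takes up six hydrogens from the rhodium surface on one face, which should place both esters and the chain mutually cis (C1, C2 and C4 set relative to one another, as a racemate), minor trans isomers being removed by chromatography.

Step 4
Reactants: 6 racemic all-cis diester
Product: 7 dimethyl (1R,2S,4S)-4-[8-(triisopropylsilyloxy)octyl]cyclohexane-1,2-dicarboxylate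
Conditions: preparative supercritical-fluid chromatography on silica-bound amylose tris(3,5-dimethylphenylcarbamate), CO2/iPrOH, 35 °C
Reagents that add atoms: none
Why: Resolution of enantiomers on a polysaccharide chiral stationary phase, chosen because the two enantiomers differ only in where the remote chain sits relative to a locally meso diester, so reagent-based resolution at the esters is expected to discriminate poorly; the (1R,2S,4S) fraction is to be identified by an independent absolute-configuration determination (for example anomalous-dispersion X-ray analysis of a crystalline derivative) and the mirror-image fraction is set aside.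

Step 5
Reactants: 7 dimethyl (1R,2S,4S)-4-[8-(triisopropylsilyloxy)octyl]cyclohexane-1,2-dicarboxylate
Product: 8 (1S,3S,6R)-3-[8-(triisopropylsilyloxy)octyl]-7,8-bis(trimethylsilyloxy)bicyclo[4.2.0]oct-7-ene
Conditions: Na dispersion (4.4 equiv), Me3SiCl (4.6 equiv), toluene, reflux, Ar, slow addition of 7; filtration and evaporation under Ar
Reagents that add atoms: chlorotrimethylsilane, C[Si](C)(C)Cl
Why: Electron transfer from sodium converts each ester carbonyl into a ketyl radical anion; the two radical centres, held cis on C1 and C2 of ring A, combine, the resulting bis-alkoxide expels two methoxides to give the fused cyclobutane-1,2-dione, and two further electrons turn this into the enediolate that Me3SiCl traps on both oxygens. The closest known reaction is the acyloin condensation in its Me3SiCl (Rühlmann) variant, which converts succinates and cis-cycloalkane-1,2-dicarboxylates into 1,2-bis(trimethylsilyloxy)cyclobutenes. Ring B closes as a four-membered ring by intramolecular reductive coupling of two exocyclic carbonyl carbons on adjacent ring atoms, so the new bond is the one that ring B will share with ring C. No stereocentre is created; C1, C2 and C4 are carried through unchanged and the tether allows only a cis ring fusion. The step needs retention at the two α-carbons and intramolecular instead of intermolecular coupling: Me3SiCl takes methoxide out as MeOSiMe3 before it can epimerise C1 or C2 or start Claisen chemistry, and the cis-1,2 geometry together with slow addition keeps the two carbonyl carbons next to each other. The triisopropylsilyl ether offers no reducible site and should pass unchanged.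

Step 6
Reactants: 8 bis(trimethylsilyloxy)cyclobutene
Product: 10 cis-7,8-diol of the bicyclo[4.2.0]octane (both hydroxyls on the concave face of ring B), via α-ketol 9 (not isolated)
Conditions: NaBH4, MeOH/THF (degassed), −20 to 0 °C
Reagents that add atoms: none
Why: Methanolysis of the bis(silyl) enediol ether releases the α-ketol, which borohydride reduces as it forms (hydride reduction of a ketone); protonation at carbon and hydride delivery should both come from the convex face of the cis-fused bicycle, anti to ring A, so the two new carbinol centres carry their hydroxyls cis to each other on the concave face.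

Step 7
Reactants: 10 cis-diol
Product: 11 cyclic thiocarbonate (1,3-dioxolane-2-thione fused to ring B)
Conditions: 1,1'-thiocarbonyldiimidazole, DMAP (cat.), toluene, 80 °C
Reagents that add atoms: 1,1'-thiocarbonyldiimidazole, S=C(n1ccnc1)n1ccnc1
Why: Thiocarbonylation of a cis-1,2-diol (first half of the Corey–Winter olefination); only a cis-diol can bridge on a cyclobutane, so any trans-diol remains as a polar mono-adduct and is removed.

Step 8
Reactants: 11 cyclic thiocarbonate
Product: 12 cis-3-[8-(triisopropylsilyloxy)octyl]bicyclo[4.2.0]oct-7-ene (ring-B cyclobutene, chain cis to the cyclobutene carbons)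
Conditions: P(OMe)3, 110 °C, Ar
Reagents that add atoms: none
Why: Corey–Winter olefination: the phosphite takes the sulfur and the resulting dioxolanylidene loses CO2 in a syn fragmentation to the cyclobutene, which erases the two carbinol centres and leaves the ring-A centres untouched; a cis-fused bicyclo[4.2.0]oct-7-ene should not ring-open at this temperature.

Step 9
Reactants: 13 cyclobutanol
Product: 14 cyclobutyl 4-methylbenzenesulfonate
Conditions: TsCl, pyridine, 0 °C
Reagents that add atoms: 4-methylbenzenesulfonyl chloride, Cc1ccc(cc1)S(=O)(=O)Cl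
Why: Sulfonylation of a secondary alcohol in pyridine, which installs the leaving group for the elimination without touching the ring.

Step 10
Reactants: 14 cyclobutyl 4-methylbenzenesulfonate
Product: 15 cyclobutene
Conditions: KOC(CH3)3, DMSO, 70 °C; 15 swept out with N2 and condensed at −78 °C
Reagents that add atoms: none
Why: E2 elimination of a secondary sulfonate with a hindered alkoxide in a dipolar aprotic solvent; the volatile alkene leaves the hot mixture as it forms and is collected cold.

Step 11
Reactants: 12 ring-B cyclobutene; 15 cyclobutene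
Product: 16 triisopropyl{[8-(ladderanyl)octyl]oxy}silane
Conditions: 15 (10 equiv), (CuOTf)2·C6H6 (5 mol%), Et2O, hν (254 nm, quartz), −20 °C, Ar; evaporation, chromatography
Reagents that add atoms: none
Why: CuOTf-catalysed alkene–alkene [2+2] photocycloaddition: both strained cis-cycloalkenes bind to monovalent copper and excitation of the bis(alkene) complex at 254 nm joins them suprafacially, 12 reacting on the convex face of ring B (anti to ring A) and the two four-membered rings ending up anti across the new ring C, which sets the four ring-C stereocentres in the cis-anti-cis ladder arrangement; the large excess of symmetrical 15 channels 12 into the cross-adduct and leaves no regiochemical question.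

Step 12
Reactants: 16 ladderane silyl ether
Product: 17 8-(ladderanyl)octan-1-ol
Conditions: Bu4NF, THF, rt
Reagents that add atoms: none
Why: Fluoride-induced cleavage of the silyl ether; the saturated hydrocarbon ladder offers no site for fluoride or base.

Step 13
Reactants: 17 8-(ladderanyl)octan-1-ol
Product: 18 8-(ladderanyl)octyl methanesulfonate
Conditions: MeSO2Cl, Et3N, CH2Cl2, 0 °C
Reagents that add atoms: methanesulfonyl chloride, CS(=O)(=O)Cl
Why: Sulfonylation of a primary alcohol to install the leaving group.

Step 14
Reactants: 18 8-(ladderanyl)octyl methanesulfonate; 19 2,2-dimethyl-1,3-dioxan-5-ol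
Product: 20 5-[8-(ladderanyl)octyloxy]-2,2-dimethyl-1,3-dioxane
Conditions: 19 (3 equiv), NaH, DMF, 0 °C; then 18, Bu4NI (cat.), 50 °C
Reagents that add atoms: none
Why: Williamson ether synthesis: SN2 displacement of the primary mesylate by the secondary alkoxide of the symmetrical acetonide, which masks both primary hydroxyls so that only the central glycerol oxygen is alkylated.

Step 15
Reactants: 20 5-[8-(ladderanyl)octyloxy]-2,2-dimethyl-1,3-dioxane
Product: 21 2-{[8-(tetracyclo[6.4.0.0(2,7).0(3,6)]dodecan-10-yl)octyl]oxy}propane-1,3-diol (target)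
Conditions: AcOH/H2O (4:1), 40 °C
Reagents that add atoms: none
Why: Acid-catalysed hydrolysis of the isopropylidene acetal; the ladderane hydrocarbon and the ether link should be stable to dilute carboxylic acid.

Compound list

1 | oct-7-yn-1-ol | OCCCCCCC#C | starting material
2 | triisopropyl(oct-7-yn-1-yloxy)silane | CC(C)[Si](OCCCCCCC#C)(C(C)C)C(C)C | intermediate
3 | dimethyl 4-bromophthalate | COC(=O)c1ccc(Br)cc1C(=O)OC | starting material
4 | dimethyl 4-[8-(triisopropylsilyloxy)oct-1-yn-1-yl]phthalate | COC(=O)c1ccc(C#CCCCCCCO[Si](C(C)C)(C(C)C)C(C)C)cc1C(=O)OC | intermediate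
5 | dimethyl 4-[8-(triisopropylsilyloxy)octyl]phthalate (not isolated) | COC(=O)c1ccc(CCCCCCCCO[Si](C(C)C)(C(C)C)C(C)C)cc1C(=O)OC | intermediate
6 | racemic dimethyl (1R*,2S*,4S*)-4-[8-(triisopropylsilyloxy)octyl]cyclohexane-1,2-dicarboxylate (all-cis; one enantiomer written) | CC(C)[Si](OCCCCCCCC[C@H]1CC[C@@H](C(=O)OC)[C@H](C1)C(=O)OC)(C(C)C)C(C)C | intermediate
7 | dimethyl (1R,2S,4S)-4-[8-(triisopropylsilyloxy)octyl]cyclohexane-1,2-dicarboxylate (single enantiomer) | CC(C)[Si](OCCCCCCCC[C@H]1CC[C@@H](C(=O)OC)[C@H](C1)C(=O)OC)(C(C)C)C(C)C | intermediate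
8 | (1S,3S,6R)-3-[8-(triisopropylsilyloxy)octyl]-7,8-bis(trimethylsilyloxy)bicyclo[4.2.0]oct-7-ene | CC(C)[Si](OCCCCCCCC[C@H]1CC[C@@H]2[C@H](C1)C(O[Si](C)(C)C)=C2O[Si](C)(C)C)(C(C)C)C(C)C | intermediate
9 | cis-fused 8-hydroxy-3-[8-(triisopropylsilyloxy)octyl]bicyclo[4.2.0]octan-7-one (not isolated; carbinol centre epimerisable and unassigned; in equilibrium with the tautomer having carbonyl and carbinol exchanged) | CC(C)[Si](OCCCCCCCC[C@H]1CC[C@@H]2[C@H](C1)C(O)C2=O)(C(C)C)C(C)C | intermediate
10 | cis-fused 3-[8-(triisopropylsilyloxy)octyl]bicyclo[4.2.0]octane-7,8-diol, hydroxyls cis to each other and on the ring-A side of ring B | CC(C)[Si](OCCCCCCCC[C@H]1CC[C@@H]2[C@H](C1)[C@H](O)[C@@H]2O)(C(C)C)C(C)C | intermediate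
11 | cyclic thiocarbonate of 10 (1,3-dioxolane-2-thione cis-fused to ring B) | CC(C)[Si](OCCCCCCCC[C@H]1CC[C@@H]2[C@H](C1)[C@@H]3OC(=S)O[C@H]23)(C(C)C)C(C)C | intermediate
12 | cis-fused 3-[8-(triisopropylsilyloxy)octyl]bicyclo[4.2.0]oct-7-ene, chain cis to the cyclobutene carbons | CC(C)[Si](OCCCCCCCC[C@H]1CC[C@@H]2[C@H](C1)C=C2)(C(C)C)C(C)C | intermediate
13 | cyclobutanol | OC1CCC1 | starting material
14 | cyclobutyl 4-methylbenzenesulfonate | Cc1ccc(cc1)S(=O)(=O)OC1CCC1 | intermediate
15 | cyclobutene | C1=CCC1 | intermediate
16 | triisopropyl{[8-(ladderanyl)octyl]oxy}silane | CC(C)[Si](OCCCCCCCC[C@H]1CC[C@@H]2[C@H](C1)[C@H]1[C@@H]3CC[C@@H]3[C@@H]21)(C(C)C)C(C)C | intermediate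
17 | 8-(ladderanyl)octan-1-ol | OCCCCCCCC[C@H]1CC[C@@H]2[C@H](C1)[C@H]1[C@@H]3CC[C@@H]3[C@@H]21 | intermediate
18 | 8-(ladderanyl)octyl methanesulfonate | CS(=O)(=O)OCCCCCCCC[C@H]1CC[C@@H]2[C@H](C1)[C@H]1[C@@H]3CC[C@@H]3[C@@H]21 | intermediate
19 | 2,2-dimethyl-1,3-dioxan-5-ol | CC1(C)OCC(O)CO1 | starting material
20 | 5-[8-(ladderanyl)octyloxy]-2,2-dimethyl-1,3-dioxane | CC1(C)OCC(CO1)OCCCCCCCC[C@H]1CC[C@@H]2[C@H](C1)[C@H]1[C@@H]3CC[C@@H]3[C@@H]21 | intermediate
21 | 2-{[8-(ladderanyl)octyl]oxy}propane-1,3-diol | OCC(CO)OCCCCCCCC[C@H]1CC[C@@H]2[C@H](C1)[C@H]1[C@@H]3CC[C@@H]3[C@@H]21 | target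

Total step count: 15. Longest linear sequence: 13 steps (steps 1 to 8 and 11 to 15, from 1 to 21). Steps 9 and 10 form the short cyclobutene branch, and 3 and 19 enter as purchased partners.

Steps most likely to fail

Step 11. Self-coupling of the ring-B cyclobutene, unequal binding of the two alkenes to copper, or syn instead of anti approach may erode the cross-cycloaddition. The fallback sets out from 12 and returns at 16, and builds ring D by ring contraction instead of bringing it in ready-made. Irradiation of 12 with purchased cyclopent-2-enone (O=C1C=CCC1; Hg lamp, Pyrex, λ > 300 nm, CH2Cl2, −20 °C) is an enone–alkene [2+2] photocycloaddition through the enone triplet, expected on the convex face of ring B with a cis-anti-cis ring C. Because the two alkene carbons of 12 differ only through the remote chain, both orientations should form: the proximal cyclopentanone photoadduct F1 (carbonyl carbon five bonds from C4 of ring A) and the distal cyclopentanone photoadduct F2 (six bonds), which are carried on together. LiN(SiMe3)2 and CF3CO2CH2CF3 in THF at −78 °C acylate the CH2 α-carbon to the proximal trifluoroacetyl ketone F3 and the distal trifluoroacetyl ketone F4. 4-Acetamidobenzenesulfonyl azide with Et3N in MeCN then effects deacylative (Regitz-type) diazo transfer to the proximal α-diazoketone F5 and the distal α-diazoketone F6. Photochemical Wolff rearrangement (Pyrex, THF/H2O) contracts the five-membered ring through the proximal ketene F7 and the distal ketene F8 to the proximal ring-D carboxylic acid F9 and the distal ring-D carboxylic acid F10. Coupling with 1-hydroxypyridine-2(1H)-thione (DCC, DMAP, dark) gives the proximal thiohydroxamate ester F11 and the distal thiohydroxamate ester F12. Visible-light photolysis with excess (CH3)3CSH at 0 °C (Barton reductive decarboxylation) removes the carboxyl carbon from both, so the two series merge in 16.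

Step 4. The enantiomers differ only in where the chain sits relative to a pseudo-symmetric diester, so chiral recognition on the stationary phase may be too weak for a clean separation. The fallback sets out from 6 and returns at 7 by classical resolution. Mild saponification (LiOH, THF/H2O, 0 °C to rt, to avoid epimerisation) should give the racemic all-cis diacid F13. Recrystallisation of its salt with the 1-phenylethylamine enantiomer that delivers the (1R,2S,4S)-diacid in the crystals should enrich one diastereomeric salt, the 1-phenylethylammonium hydrogen (1R,2S,4S)-dicarboxylate F14. Acidification with cold aqueous KHSO4 frees the (1R,2S,4S)-diacid F15, which Me3SiCHN2 in MeOH/toluene re-esterifies to 7.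

Step 6. Epimerisation of the α-ketol before reduction, or hydride delivery from the concave face, would break the cis relationship of the two hydroxyls that the cyclic thiocarbonate needs. The fallback sets out from 8 and returns at 10. Hydrogenation of the strained enediol-ether double bond (H2, 5 bar, Pd/C, hexane) should add both hydrogens syn from the convex face to give the cis-7,8-bis(trimethylsilyloxy)bicyclo[4.2.0]octane F16. K2CO3 in MeOH then removes both silyl groups to give 10 with the cis relationship fixed by the syn addition.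

Further compounds
F1 | step 11 | proximal cyclopentanone photoadduct (rings A–B–C with a cis-fused cyclopentanone anti to ring B, C=O five bonds from C4) | CC(C)[Si](OCCCCCCCC[C@H]1CC[C@@H]2[C@H](C1)[C@H]1[C@@H]3C(=O)CC[C@@H]3[C@@H]21)(C(C)C)C(C)C
F2 | step 11 | distal cyclopentanone photoadduct (as F1 with C=O six bonds from C4) | CC(C)[Si](OCCCCCCCC[C@H]1CC[C@@H]2[C@H](C1)[C@H]1[C@@H]3CCC(=O)[C@@H]3[C@@H]21)(C(C)C)C(C)C
F3 | step 11 | proximal trifluoroacetyl ketone (diketo form written) | CC(C)[Si](OCCCCCCCC[C@H]1CC[C@@H]2[C@H](C1)[C@H]1[C@@H]3C(=O)C(C(=O)C(F)(F)F)C[C@@H]3[C@@H]21)(C(C)C)C(C)C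
F4 | step 11 | distal trifluoroacetyl ketone (diketo form written) | CC(C)[Si](OCCCCCCCC[C@H]1CC[C@@H]2[C@H](C1)[C@H]1[C@@H]3CC(C(=O)C(F)(F)F)C(=O)[C@@H]3[C@@H]21)(C(C)C)C(C)C
F5 | step 11 | proximal α-diazoketone | CC(C)[Si](OCCCCCCCC[C@H]1CC[C@@H]2[C@H](C1)[C@H]1[C@@H]3C(=O)C(=[N+]=[N-])C[C@@H]3[C@@H]21)(C(C)C)C(C)C
F6 | step 11 | distal α-diazoketone | CC(C)[Si](OCCCCCCCC[C@H]1CC[C@@H]2[C@H](C1)[C@H]1[C@@H]3CC(=[N+]=[N-])C(=O)[C@@H]3[C@@H]21)(C(C)C)C(C)C
F7 | step 11 | proximal ring-D ketene | CC(C)[Si](OCCCCCCCC[C@H]1CC[C@@H]2[C@H](C1)[C@H]1[C@@H]3C(=C=O)C[C@@H]3[C@@H]21)(C(C)C)C(C)C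
F8 | step 11 | distal ring-D ketene | CC(C)[Si](OCCCCCCCC[C@H]1CC[C@@H]2[C@H](C1)[C@H]1[C@@H]3CC(=C=O)[C@@H]3[C@@H]21)(C(C)C)C(C)C
F9 | step 11 | proximal ring-D carboxylic acid (carboxyl-bearing carbon as epimer mixture, unassigned) | CC(C)[Si](OCCCCCCCC[C@H]1CC[C@@H]2[C@H](C1)[C@H]1[C@@H]3C(C(=O)O)C[C@@H]3[C@@H]21)(C(C)C)C(C)C
F10 | step 11 | distal ring-D carboxylic acid (epimer mixture, unassigned) | CC(C)[Si](OCCCCCCCC[C@H]1CC[C@@H]2[C@H](C1)[C@H]1[C@@H]3CC(C(=O)O)[C@@H]3[C@@H]21)(C(C)C)C(C)C
F11 | step 11 | proximal thiohydroxamate ester (2-thioxopyridin-1(2H)-yl ester) | CC(C)[Si](OCCCCCCCC[C@H]1CC[C@@H]2[C@H](C1)[C@H]1[C@@H]3C(C(=O)ON4C=CC=CC4=S)C[C@@H]3[C@@H]21)(C(C)C)C(C)C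
F12 | step 11 | distal thiohydroxamate ester (2-thioxopyridin-1(2H)-yl ester) | CC(C)[Si](OCCCCCCCC[C@H]1CC[C@@H]2[C@H](C1)[C@H]1[C@@H]3CC(C(=O)ON4C=CC=CC4=S)[C@@H]3[C@@H]21)(C(C)C)C(C)C
F13 | step 4 | racemic all-cis-4-[8-(triisopropylsilyloxy)octyl]cyclohexane-1,2-dicarboxylic acid (one enantiomer written) | CC(C)[Si](OCCCCCCCC[C@H]1CC[C@@H](C(=O)O)[C@H](C1)C(=O)O)(C(C)C)C(C)C
F14 | step 4 | 1-phenylethylammonium hydrogen (1R,2S,4S)-4-[8-(triisopropylsilyloxy)octyl]cyclohexane-1,2-dicarboxylate (single diastereomer; the structure does not show the hand of the amine) | CC(C)[Si](OCCCCCCCC[C@H]1CC[C@@H](C(=O)[O-])[C@H](C1)C(=O)O)(C(C)C)C(C)C.CC([NH3+])c1ccccc1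
F15 | step 4 | (1R,2S,4S)-4-[8-(triisopropylsilyloxy)octyl]cyclohexane-1,2-dicarboxylic acid | CC(C)[Si](OCCCCCCCC[C@H]1CC[C@@H](C(=O)O)[C@H](C1)C(=O)O)(C(C)C)C(C)C
F16 | step 6 | cis-fused 3-[8-(triisopropylsilyloxy)octyl]-7,8-bis(trimethylsilyloxy)bicyclo[4.2.0]octane, silyloxy groups cis on the ring-A side | CC(C)[Si](OCCCCCCCC[C@H]1CC[C@@H]2[C@H](C1)[C@H](O[Si](C)(C)C)[C@@H]2O[Si](C)(C)C)(C(C)C)C(C)C
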